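**Strategy.** The route rests on reading the C9–C8–C8'–C9' backbone shared by the two tetrahydrofuran rings as a butenolide: C9 is the carbonyl, C9' a menthyl acetal carbon, and C8 and C8' are the α- and β-carbons that each carry one benzylic carbon (C7, C7'). One three-component operation on (5S)-5-menthyloxy-2(5H)-furanone joins C7'–C8' by conjugate addition of the lithiated dithiane of O-prenylvanillin and C7–C8 by aldol capture of TIPS-vanillin, fixing C8 and C8' trans. Unmasking, hydride reduction and a stereoconvergent acid-mediated double ring closure then build both ether rings with exo aryl groups; desilylation ends the synthesis.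

Key step: step 6

Remark on the chemistry: lignan numbering is used (C7/C7' benzylic, C8/C8' ring fusion, C9/C9' OCH2). The target is (7R,8S,7'R,8'S) with both aryl groups exo on the cis-fused bicycle, and the (5S) acetal from (+)-menthol leads to this (8S,8'S) series. The carbinol configurations made before step 9 are assumed not to matter, because that step re-forms C7 and C7' from benzylic cations.

Step 1
Reactants: 1 furfural
Product: 3 5-hydroxyfuran-2(5H)-one (racemic hemiacetal), via furfural endoperoxide 2 (not isolated)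
Conditions: O2, rose bengal (cat.), hν (visible), MeOH, 20 °C
Reagents that add atoms: oxygen, O=O
Why: Dye-sensitised singlet-oxygen [4+2] photooxygenation of the furan gives endoperoxide 2, which methanol opens with loss of the formyl carbon as methyl formate, a known entry to the hydroxybutenolide.

Step 2
Reactants: 3 5-hydroxyfuran-2(5H)-one; 4 (+)-menthol [(1S,2R,5S)-menthol]
Product: 6 (5S)-5-[(1S,2R,5S)-menthyloxy]furan-2(5H)-one, via C5-epimeric menthyl acetal mixture 5 (not isolated)
Conditions: CSA (cat.), toluene, reflux, azeotropic removal of water; crystallisation from petroleum ether, −20 °C; mother liquor re-equilibrated (CSA) and recrystallised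
Reagents that add atoms: none
Why: Acid-catalysed acetalisation of the cyclic hemiacetal gives both C5 epimers, which interconvert through the oxocarbenium ion, so crystallisation should drain the mixture into the less soluble (5S) epimer (crystallisation-induced diastereomer transformation), the menthyl group thereby fixing C5.

Step 3
Reactants: 7 vanillin; 8 1,3-propanedithiol
Product: 9 2-(4-hydroxy-3-methoxyphenyl)-1,3-dithiane
Conditions: BF3·OEt2 (0.2 equiv), CH2Cl2, 0 °C → rt
Reagents that add atoms: none
Why: Lewis-acid-catalysed dithioacetalisation of an aromatic aldehyde tolerates the free phenol, and doing it before prenylation keeps the acid-labile allylic ether away from BF3 and thiol.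

Step 4
Reactants: 9 2-(4-hydroxy-3-methoxyphenyl)-1,3-dithiane
Product: 10 2-[3-methoxy-4-(3-methylbut-2-enyloxy)phenyl]-1,3-dithiane
Conditions: prenyl bromide, K2CO3, DMF, rt
Reagents that add atoms: prenyl bromide (1-bromo-3-methylbut-2-ene), CC(C)=CCBr
Why: Williamson O-alkylation of the potassium phenoxide by the allylic bromide (SN2) should be clean because the thioacetal sulfurs are far weaker nucleophiles than the phenoxide.

Step 5
Reactants: 7 vanillin
Product: 11 3-methoxy-4-(triisopropylsilyloxy)benzaldehyde
Conditions: TIPSCl, imidazole, DMF, rt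
Reagents that add atoms: triisopropylsilyl chloride, CC(C)[Si](Cl)(C(C)C)C(C)C
Why: Standard imidazole-mediated silylation of a phenol; the bulky TIPS ether is chosen to survive the organolithium step, hydride and mild acid, and to leave with fluoride at the end.

Step 6
Reactants: 10 2-[3-methoxy-4-(3-methylbut-2-enyloxy)phenyl]-1,3-dithiane; 6 (5S)-5-[(1S,2R,5S)-menthyloxy]furan-2(5H)-one; 11 3-methoxy-4-(triisopropylsilyloxy)benzaldehyde
Product: 14 (3R,4S,5S)-3-{hydroxy[3-methoxy-4-(triisopropylsilyloxy)phenyl]methyl}-4-{2-[3-methoxy-4-(3-methylbut-2-enyloxy)phenyl]-1,3-dithian-2-yl}-5-[(1S,2R,5S)-menthyloxy]dihydrofuran-2(3H)-one (mixture of C7 carbinol epimers), via 2-lithio-1,3-dithiane 12 (not isolated), via lithium lactone enolate 13 (not isolated)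
Conditions: n-BuLi (1.0 equiv), THF, −78 → −30 °C; then 6, −78 °C; then 11, −78 °C; AcOH/THF quench at −78 °C
Reagents that add atoms: none
Why: n-BuLi removes the C2–H of dithiane 10 to give the sulfur-stabilised carbanion 12, which adds 1,4 to butenolide 6 at the β-carbon (C8') to form lithium enolate 13, and 13 then adds through C8 to the carbonyl of aldehyde 11 before a cold acetic acid quench. This is the known tandem conjugate addition–aldol (Michael–aldol three-component coupling) of 2-lithio-2-aryl-1,3-dithianes with 5-alkoxy-2(5H)-furanones. No ring is closed; the lactone serves only as a template that is opened in step 8. C8' is controlled by the acetal centre C9', whose menthyloxy group blocks one face so that the carbanion enters anti to it, and C8 is controlled by the bulky dithianyl group on C8', the aldehyde approaching the enolate anti to it to give the 3,4-trans lactone; the carbinol centre C7 is not controlled and need not be. The step needs 1,4- over 1,2-addition, which the soft, hindered dithianyl anion secures, and clean enolate capture without proton transfer or retro-aldol, which the non-enolisable aldehyde, the inert TIPS and prenyl ethers and the quench at −78 °C secure.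

Step 7
Reactants: 14 the dithianyl aldol lactone
Product: 15 (3R,4S,5S)-3-{hydroxy[3-methoxy-4-(triisopropylsilyloxy)phenyl]methyl}-4-[3-methoxy-4-(3-methylbut-2-enyloxy)benzoyl]-5-[(1S,2R,5S)-menthyloxy]dihydrofuran-2(3H)-one
Conditions: MeI (excess), CaCO3, MeCN–H2O (4:1), 40 °C
Reagents that add atoms: water, O
Why: Alkylative dethioacetalisation: S-methylation turns one sulfur into a leaving group and the aryl-stabilised thionium ion is hydrolysed to the aryl ketone, while this buffered, metal-free medium spares the prenyl alkene (which mercury(II) or halonium reagents would attack), the acetal, the silyl ether and the lactone.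

Step 8
Reactants: 15 the keto lactone
Product: 16 (2S,3S)-2,3-bis(hydroxymethyl)-1-[3-methoxy-4-(triisopropylsilyloxy)phenyl]-4-[3-methoxy-4-(3-methylbut-2-enyloxy)phenyl]butane-1,4-diol (mixture of epimers at C1 = C7 and C4 = C7')
Conditions: LiAlH4, THF, 0 °C → rt; aq. NaOH work-up
Reagents that add atoms: none
Why: Exhaustive LiAlH4 reduction turns the ketone into the C7' carbinol and the lactone carbonyl into the C9 alcohol, and the ring-opened hemiacetal alkoxide expels menthoxide to an aldehyde that is reduced to the C9' alcohol; C8 and C8' are untouched and the new carbinol centre need not be controlled.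

Step 9
Reactants: 16 the tetraol
Product: 17 triisopropyl{2-methoxy-4-[(1R,3aS,4R,6aS)-4-[3-methoxy-4-(3-methylbut-2-enyloxy)phenyl]tetrahydro-1H,3H-furo[3,4-c]furan-1-yl]phenoxy}silane
Conditions: CSA (0.1 equiv), 4 Å MS, CH2Cl2 (0.01 M), 0 °C → rt; Et3N quench
Reagents that add atoms: none
Why: Acid-catalysed dehydrative cycloetherification (SN1), the usual closure for furofuran lignans: each para-oxygenated benzylic carbinol ionises to a stabilised benzylic cation that is captured in a five-membered ring closure by the primary hydroxyl (O on C9' at C7, O on C9 at C7'), so all carbinol epimers should converge, and under kinetic control each aryl group should end up exo, trans to the neighbouring ring-fusion substituent, which sets C7 and C7' as R.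

Step 10
Reactants: 17 the TIPS-protected furofuran
Product: 18 4-[(1R,3aS,4R,6aS)-4-[3-methoxy-4-(3-methylbut-2-enyloxy)phenyl]tetrahydro-1H,3H-furo[3,4-c]furan-1-yl]-2-methoxyphenol (target)
Conditions: TBAF, AcOH, THF, 0 °C
Reagents that add atoms: none
Why: Fluoride-induced cleavage of the aryl silyl ether, buffered with acetic acid, should free the phenol without touching the prenyl ether or the benzylic ether stereocentres.

**Compound list**

1 | furfural | O=Cc1ccco1 | starting material
2 | 1-formyl-2,3,7-trioxabicyclo[2.2.1]hept-5-ene (furfural endoperoxide) | O=CC12OOC(O1)C=C2 | intermediate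
3 | 5-hydroxyfuran-2(5H)-one (racemic) | O=C1OC(O)C=C1 | intermediate
4 | (+)-menthol, (1S,2R,5S) | CC(C)[C@H]1CC[C@H](C)C[C@@H]1O | starting material
5 | 5-[(1S,2R,5S)-menthyloxy]furan-2(5H)-one, mixture of C5 epimers | CC(C)[C@H]1CC[C@H](C)C[C@@H]1OC2OC(=O)C=C2 | intermediate
6 | (5S)-5-[(1S,2R,5S)-menthyloxy]furan-2(5H)-one | CC(C)[C@H]1CC[C@H](C)C[C@@H]1O[C@H]2OC(=O)C=C2 | intermediate
7 | vanillin | COc1cc(C=O)ccc1O | starting material
8 | 1,3-propanedithiol | SCCCS | starting material
9 | 2-(4-hydroxy-3-methoxyphenyl)-1,3-dithiane | COc1cc(C2SCCCS2)ccc1O | intermediate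
10 | 2-[3-methoxy-4-(3-methylbut-2-enyloxy)phenyl]-1,3-dithiane | COc1cc(C2SCCCS2)ccc1OCC=C(C)C | intermediate
11 | 3-methoxy-4-(triisopropylsilyloxy)benzaldehyde | COc1cc(C=O)ccc1O[Si](C(C)C)(C(C)C)C(C)C | intermediate
12 | 2-lithio-2-[3-methoxy-4-(3-methylbut-2-enyloxy)phenyl]-1,3-dithiane | [Li]C1(c2ccc(OCC=C(C)C)c(OC)c2)SCCCS1 | intermediate
13 | lithium enolate of (4S,5S)-4-{2-[3-methoxy-4-(3-methylbut-2-enyloxy)phenyl]-1,3-dithian-2-yl}-5-[(1S,2R,5S)-menthyloxy]dihydrofuran-2(3H)-one | CC(C)[C@H]1CC[C@H](C)C[C@@H]1O[C@H]2OC(O[Li])=C[C@@H]2C2(c3ccc(OCC=C(C)C)c(OC)c3)SCCCS2 | intermediate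
14 | (3R,4S,5S)-3-{hydroxy[3-methoxy-4-(triisopropylsilyloxy)phenyl]methyl}-4-{2-[3-methoxy-4-(3-methylbut-2-enyloxy)phenyl]-1,3-dithian-2-yl}-5-[(1S,2R,5S)-menthyloxy]dihydrofuran-2(3H)-one, carbinol epimers | CC(C)[C@H]1CC[C@H](C)C[C@@H]1O[C@H]2OC(=O)[C@@H](C(O)c3ccc(O[Si](C(C)C)(C(C)C)C(C)C)c(OC)c3)[C@@H]2C2(c3ccc(OCC=C(C)C)c(OC)c3)SCCCS2 | intermediate
15 | (3R,4S,5S)-3-{hydroxy[3-methoxy-4-(triisopropylsilyloxy)phenyl]methyl}-4-[3-methoxy-4-(3-methylbut-2-enyloxy)benzoyl]-5-[(1S,2R,5S)-menthyloxy]dihydrofuran-2(3H)-one, carbinol epimers | CC(C)[C@H]1CC[C@H](C)C[C@@H]1O[C@H]2OC(=O)[C@@H](C(O)c3ccc(O[Si](C(C)C)(C(C)C)C(C)C)c(OC)c3)[C@@H]2C(=O)c2ccc(OCC=C(C)C)c(OC)c2 | intermediate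
16 | (2S,3S)-2,3-bis(hydroxymethyl)-1-[3-methoxy-4-(triisopropylsilyloxy)phenyl]-4-[3-methoxy-4-(3-methylbut-2-enyloxy)phenyl]butane-1,4-diol, epimers at C1 and C4 | OC[C@@H](C(O)c1ccc(O[Si](C(C)C)(C(C)C)C(C)C)c(OC)c1)[C@@H](CO)C(O)c1ccc(OCC=C(C)C)c(OC)c1 | intermediate
17 | triisopropyl{2-methoxy-4-[(1R,3aS,4R,6aS)-4-[3-methoxy-4-(3-methylbut-2-enyloxy)phenyl]tetrahydro-1H,3H-furo[3,4-c]furan-1-yl]phenoxy}silane | COc1cc([C@@H]2OC[C@@H]3[C@H]2CO[C@H]3c2ccc(OCC=C(C)C)c(OC)c2)ccc1O[Si](C(C)C)(C(C)C)C(C)C | intermediate
18 | 4-[(1R,3aS,4R,6aS)-4-[3-methoxy-4-(3-methylbut-2-enyloxy)phenyl]tetrahydro-1H,3H-furo[3,4-c]furan-1-yl]-2-methoxyphenol, (7R,8S,7'R,8'S) | COc1cc([C@@H]2OC[C@@H]3[C@H]2CO[C@H]3c2ccc(OCC=C(C)C)c(OC)c2)ccc1O | target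

**Step count and risks**

Total steps: 10. Longest linear sequence: 7 steps (steps 1, 2, 6, 7, 8, 9, 10; the branch through steps 3, 4, 6–10 is equally long).

Steps most likely to fail:

1. Step 6. After the conjugate addition, capture of the enolate by the hindered aldehyde may be incomplete, the aldolate may revert on warming, or proton transfer may quench the enolate, leaving only the conjugate adduct. The fallback separates the two bond formations. It sets out from 6 and 10: the conjugate addition is run alone and protonated at −78 °C, and the (4S,5S) conjugate adduct F1 is isolated. Enolate 13 is then regenerated from F1 with LDA in THF at −78 °C (directed aldol of a preformed lactone enolate, with counter-ion exchange to zinc if needed) and treated with 11, which returns to the route at 14.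

2. Step 9. Exo selectivity may be incomplete because exo and endo aryl isomers are close in energy; a benzylic cation may be captured by the other benzylic hydroxyl to give a 2,5-diaryl tetrahydrofuran; or the acid may strip the prenyl group. The fallback closes the rings one at a time while the second benzylic carbon is still masked. It sets out from 14: LiAlH4 should give the (8S,8'S) dithiane triol F2, in which only C7 can ionise and only the C9' hydroxyl can close a five-membered ring. CSA should therefore give the 2,3-trans monocyclic ether F3, where thermodynamic preference also favours the trans aryl group. MeI/CaCO3 then unmasks the hydroxy ketone F4, NaBH4 gives the diol F5, and a second CSA closure with a single nucleophile present returns to the route at 17.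

3. Step 7. S-alkylation at the hindered, fully substituted dithiane carbon may be slow, and the keto lactone, whose ketone lies β to the acyloxy oxygen on C9', may undergo β-elimination or epimerise at C8' on prolonged heating. The fallback unmasks the ketone after the hydride step. It sets out from 14: LiAlH4 gives the dithiane triol F2 (the compound already met in the fallback for step 9). MeI/CaCO3 in aqueous MeCN then hydrolyses the thioketal with internal capture of the thionium ion by a neighbouring hydroxyl, giving the hydroxy ketone F6 (in equilibrium with its cyclic hemiketal), which has no acyloxy leaving group. NaBH4 in MeOH reduces F6 to the tetraol, returning to the route at 16.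

**Further compounds**

F1 | step 6 | (4S,5S)-4-{2-[3-methoxy-4-(3-methylbut-2-enyloxy)phenyl]-1,3-dithian-2-yl}-5-[(1S,2R,5S)-menthyloxy]dihydrofuran-2(3H)-one | CC(C)[C@H]1CC[C@H](C)C[C@@H]1O[C@H]2OC(=O)C[C@@H]2C2(c3ccc(OCC=C(C)C)c(OC)c3)SCCCS2
F2 | step 9 | (8S,8'S) dithiane triol: 2-(hydroxymethyl)-3-{hydroxy[3-methoxy-4-(triisopropylsilyloxy)phenyl]methyl}-4-hydroxy-1-[2-aryl-1,3-dithian-2-yl]butane skeleton, aryl = 3-methoxy-4-(3-methylbut-2-enyloxy)phenyl, C7 epimers | OC[C@@H](C(O)c1ccc(O[Si](C(C)C)(C(C)C)C(C)C)c(OC)c1)[C@@H](CO)C1(c2ccc(OCC=C(C)C)c(OC)c2)SCCCS1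
F3 | step 9 | [(2R,3S,4S)-2-[3-methoxy-4-(triisopropylsilyloxy)phenyl]-4-{2-[3-methoxy-4-(3-methylbut-2-enyloxy)phenyl]-1,3-dithian-2-yl}tetrahydrofuran-3-yl]methanol | COc1cc([C@@H]2OC[C@@H](C3(c4ccc(OCC=C(C)C)c(OC)c4)SCCCS3)[C@H]2CO)ccc1O[Si](C(C)C)(C(C)C)C(C)C
F4 | step 9 | (7R,8S,8'S) hydroxy ketone: the tetrahydrofuran of F3 with the dithiane replaced by a 3-methoxy-4-(3-methylbut-2-enyloxy)benzoyl group | COc1cc([C@@H]2OC[C@@H](C(=O)c3ccc(OCC=C(C)C)c(OC)c3)[C@H]2CO)ccc1O[Si](C(C)C)(C(C)C)C(C)C
F5 | step 9 | (7R,8S,8'S) diol: the tetrahydrofuran of F4 with the ketone reduced to the carbinol, C7' epimers | COc1cc([C@@H]2OC[C@@H](C(O)c3ccc(OCC=C(C)C)c(OC)c3)[C@H]2CO)ccc1O[Si](C(C)C)(C(C)C)C(C)C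
F6 | step 7 | (2S,3S)-4-hydroxy-2,3-bis(hydroxymethyl)-4-[3-methoxy-4-(triisopropylsilyloxy)phenyl]-1-[3-methoxy-4-(3-methylbut-2-enyloxy)phenyl]butan-1-one, C7 epimers | OC[C@@H](C(O)c1ccc(O[Si](C(C)C)(C(C)C)C(C)C)c(OC)c1)[C@@H](CO)C(=O)c1ccc(OCC=C(C)C)c(OC)c1
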